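**Retrosynthetic overview**
- Target ⇐ Luche 1,2-reduction of the C4 ketone of the 3-O-benzoyl enone (C4-OH ends trans to the benzoate).
- Enone ⇐ benzoate opening, at C3 (α to the ketone, inversion), of a cis-epoxy γ-hydroxy enone; this sets the trans 2-OH/3-OBz pair.
- Epoxy enone ⇐ ketal hydrolysis of an epoxy quinol ketal whose quaternary C1 comes from the key C–C bond: C-lithiated lithium methoxide (the formaldehyde carbon made nucleophilic) adds to the ketone of an epoxy-quinone monoketal anti to the epoxide, and the primary alkoxide is benzoylated in the same flask.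
- Epoxy-quinone monoketal ⇐ catalytic enantioselective mono-epoxidation of p-benzoquinone mono(dimethyl ketal).
- Rings: the carbocycle is bought intact (no ring-forming C–C step); the only ring made is the oxirane (step 1), and it is opened in step 4.

Assumption: of the two pseudo-enantiomeric cinchona phase-transfer catalysts, the one that gives the (1S,6R)-epoxide is used (written below as the cinchonidinium salt; the sense of induction is not established for this substrate and must be checked on the first run).

Step 1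
Reactants: 1 4,4-dimethoxycyclohexa-2,5-dien-1-one
Product: 2 (1S,6R)-5,5-dimethoxy-7-oxabicyclo[4.1.0]hept-3-en-2-one
Conditions: tBuOOH (1.2 equiv), NaOH (aq, 0.2 equiv), N-benzylcinchonidinium chloride (10 mol %), toluene, 0 °C; recrystallise to raise ee
Reagents that add atoms: tert-butyl hydroperoxide, CC(C)(C)OO
Why: Weitz–Scheffer nucleophilic epoxidation under chiral phase-transfer catalysis, in which the ion-paired tBuOO− adds to one of the two homotopic enone alkenes of the mirror-symmetric dienone and ring closure gives the cis-fused oxirane (the future C2 and C3, oxygen on the β face), the basic medium leaving the ketal intact.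

Step 2
Reactants: 2 (1S,6R)-5,5-dimethoxy-7-oxabicyclo[4.1.0]hept-3-en-2-one; 3 (tributylstannyl)methanol
Product: 6 [(1S,2S,6R)-2-hydroxy-5,5-dimethoxy-7-oxabicyclo[4.1.0]hept-3-en-2-yl]methyl benzoate, via lithium lithiomethanolate 4 (not isolated), via dilithium dialkoxide 5 (not isolated)
Conditions: 3, nBuLi (2.0 equiv), THF, −78 to −20 °C; then 2, −78 °C; then BzCl (1.0 equiv), −78 to −40 °C; NH4Cl (aq)
Reagents that add atoms: benzoyl chloride, O=C(Cl)c1ccccc1
Why: Tin–lithium exchange gives unprotected C,O-dilithiated methanol, a hydroxymethyl anion (formaldehyde d1 reagent), whose 1,2-addition to the non-enolisable ketone goes anti to the adjacent epoxide C–O bond (Felkin–Anh and steric control), so the new tertiary alkoxide is cis to the oxirane and the CH2O arm trans (quaternary C1 set), after which one equivalent of BzCl acylates only the unhindered primary lithium alkoxide.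

Step 3
Reactants: 6 [(1S,2S,6R)-2-hydroxy-5,5-dimethoxy-7-oxabicyclo[4.1.0]hept-3-en-2-yl]methyl benzoate
Product: 7 [(1R,5S,6S)-5-hydroxy-2-oxo-7-oxabicyclo[4.1.0]hept-3-en-5-yl]methyl benzoate
Conditions: (CO2H)2 (5 % aq), SiO2, CH2Cl2, rt
Reagents that add atoms: water, O
Why: Mild acid-catalysed ketal hydrolysis through the vinyl-stabilised oxocarbenium ion unmasks the C4 ketone as an enone without touching the oxirane, the tertiary alcohol or the ester, and no stereocentre is involved.

Step 4
Reactants: 7 [(1R,5S,6S)-5-hydroxy-2-oxo-7-oxabicyclo[4.1.0]hept-3-en-5-yl]methyl benzoate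
Product: 8 [(1S,5S,6S)-5-(benzoyloxy)-1,6-dihydroxy-4-oxocyclohex-2-en-1-yl]methyl benzoate
Conditions: PhCO2H (2 equiv), Ti(OiPr)4 (1.5 equiv), CH2Cl2, 0 °C to rt
Reagents that add atoms: benzoic acid, O=C(O)c1ccccc1
Why: Titanium-alkoxide-assisted opening of a 2,3-epoxy alcohol (Sharpless type), in which titanium bound to the tertiary C1 oxygen delivers benzoate to the distal oxirane carbon C3, which is also α to the ketone and much less hindered than neopentyl C2, so SN2 inversion gives 3α-OBz trans to the retained 2β-OH.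

Step 5
Reactants: 8 [(1S,5S,6S)-5-(benzoyloxy)-1,6-dihydroxy-4-oxocyclohex-2-en-1-yl]methyl benzoate
Product: 9 [(1S,4S,5R,6S)-5-(benzoyloxy)-1,4,6-trihydroxycyclohex-2-en-1-yl]methyl benzoate (1α-benzoyloxymethyl-3α-benzoyloxycyclohex-5-en-1β,2β,4β-triol)
Conditions: NaBH4, CeCl3·7H2O, MeOH, −78 °C
Reagents that add atoms: none
Why: Luche reduction gives clean 1,2-hydride addition to the enone, and axial attack on the half-chair with the 3-benzoate equatorial delivers the equatorial 4β-alcohol trans to the 3α-benzoate, the benzoates being inert at −78 °C.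

**Compound list**
1 | 4,4-dimethoxycyclohexa-2,5-dien-1-one (p-benzoquinone mono(dimethyl ketal)) | COC1(OC)C=CC(=O)C=C1 | starting material
2 | (1S,6R)-5,5-dimethoxy-7-oxabicyclo[4.1.0]hept-3-en-2-one (cis-epoxide α,β to the ketone) | O=C1C=CC(OC)(OC)[C@@H]2O[C@H]12 | intermediate
3 | (tributylstannyl)methanol | CCCC[Sn](CCCC)(CCCC)CO | starting material
4 | lithium lithiomethanolate (C,O-dilithiated methanol, LiCH2OLi; not isolated) | [Li]CO[Li] | intermediate
5 | dilithium (1S,2S,6R)-5,5-dimethoxy-2-(oxidomethyl)-7-oxabicyclo[4.1.0]hept-3-en-2-olate (tertiary O cis to the oxirane; not isolated) | [Li]OC[C@@]1(O[Li])C=CC(OC)(OC)[C@@H]2O[C@H]12 | intermediate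
6 | [(1S,2S,6R)-2-hydroxy-5,5-dimethoxy-7-oxabicyclo[4.1.0]hept-3-en-2-yl]methyl benzoate (tertiary OH cis to the oxirane, CH2OBz trans) | O=C(OC[C@@]1(O)C=CC(OC)(OC)[C@@H]2O[C@H]12)c1ccccc1 | intermediate
7 | [(1R,5S,6S)-5-hydroxy-2-oxo-7-oxabicyclo[4.1.0]hept-3-en-5-yl]methyl benzoate (epoxy γ-hydroxy enone) | O=C(OC[C@@]1(O)C=CC(=O)[C@@H]2O[C@H]12)c1ccccc1 | intermediate
8 | [(1S,5S,6S)-5-(benzoyloxy)-1,6-dihydroxy-4-oxocyclohex-2-en-1-yl]methyl benzoate (1-OH and 6-OH cis, 5-OBz trans to 6-OH) | O=C(OC[C@@]1(O)C=CC(=O)[C@@H](OC(=O)c2ccccc2)[C@@H]1O)c1ccccc1 | intermediate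
9 | [(1S,4S,5R,6S)-5-(benzoyloxy)-1,4,6-trihydroxycyclohex-2-en-1-yl]methyl benzoate | O=C(OC[C@@]1(O)C=C[C@H](O)[C@@H](OC(=O)c2ccccc2)[C@@H]1O)c1ccccc1 | target

**Totals and risks**
Total step count: 5. Longest linear sequence: 5 steps (1 to 9).

Most likely to fail, first: step 1. The ee on this unsubstituted dienone may be only moderate and the absolute sense is assumed. The fallback moves the source of asymmetry behind the C–C bond. Setting out from 1, the dianion 4 is added to the ketone to give dilithium 4,4-dimethoxy-1-(oxidomethyl)cyclohexa-2,5-dien-1-olate F1. Benzoylation in the same flask gives the achiral (1-hydroxy-4,4-dimethoxycyclohexa-2,5-dien-1-yl)methyl benzoate F2. Its tertiary bis-allylic hydroxyl then directs a desymmetrising epoxidation (VO(OiPr)3, chiral bis-hydroxamic acid ligand, cumene hydroperoxide, toluene, 0 °C). Oxygen is delivered syn to the OH onto one of the two enantiotopic alkenes, and the route is rejoined at 6.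

Second: step 2. The unprotected dianion may be too basic for the epoxy enone, face selectivity may be incomplete, or the mono-benzoylation may be unselective. The fallback uses a silicon-masked hydroxymethyl anion and separates the acylation. Setting out from 2, the Grignard reagent ClMgCH2SiMe2(OiPr) (THF, 0 °C) adds anti to the oxirane to give (1S,2R,6R)-2-{[dimethyl(propan-2-yloxy)silyl]methyl}-5,5-dimethoxy-7-oxabicyclo[4.1.0]hept-3-en-2-ol F3. Tamao oxidation of the C–Si bond (H2O2, KF, KHCO3, THF/MeOH) gives (1S,2S,6R)-2-(hydroxymethyl)-5,5-dimethoxy-7-oxabicyclo[4.1.0]hept-3-en-2-ol F4. BzCl/pyridine at −20 °C esterifies only the primary hydroxyl, and the route is rejoined at 6.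

Third: step 4. Possible failures are benzoyl migration to O2, participation of the C7 benzoate at C2, or β-elimination of the α-acyloxy β-hydroxy ketone. The fallback reverses the order of the last two operations. Setting out from 7, Luche reduction (hydride anti to the oxirane) gives [(1S,2S,5S,6S)-2,5-dihydroxy-7-oxabicyclo[4.1.0]hept-3-en-2-yl]methyl benzoate F5. The Ti(OiPr)4/PhCO2H opening at C3 is then done last, at the alcohol oxidation level where no enolisation or elimination is possible. The product is 9 directly; regiocontrol is less certain here because both flanking hydroxyls can bind titanium.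

Further compounds
F1 | step 1 | dilithium 4,4-dimethoxy-1-(oxidomethyl)cyclohexa-2,5-dien-1-olate | [Li]OCC1(O[Li])C=CC(OC)(OC)C=C1
F2 | step 1 | (1-hydroxy-4,4-dimethoxycyclohexa-2,5-dien-1-yl)methyl benzoate | O=C(OCC1(O)C=CC(OC)(OC)C=C1)c1ccccc1
F3 | step 2 | (1S,2R,6R)-2-{[dimethyl(propan-2-yloxy)silyl]methyl}-5,5-dimethoxy-7-oxabicyclo[4.1.0]hept-3-en-2-ol | CC(C)O[Si](C)(C)C[C@@]1(O)C=CC(OC)(OC)[C@@H]2O[C@H]12
F4 | step 2 | (1S,2S,6R)-2-(hydroxymethyl)-5,5-dimethoxy-7-oxabicyclo[4.1.0]hept-3-en-2-ol | OC[C@@]1(O)C=CC(OC)(OC)[C@@H]2O[C@H]12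
F5 | step 4 | [(1S,2S,5S,6S)-2,5-dihydroxy-7-oxabicyclo[4.1.0]hept-3-en-2-yl]methyl benzoate | O=C(OC[C@@]1(O)C=C[C@H](O)[C@@H]2O[C@H]12)c1ccccc1
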